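**Plan** (flavan numbering; ring D is the pyran fused to ring B)
1. Cuts: the 5′-O–CH3 bond (made last in reverse, cleaved last forward). The C6–C(CH3)2 bond of ring A, traced back through a [3,3] shift to a 7-O-prenyl ether. O1–C2 of ring C. C3–C4, as the C=C of a chalcone. In ring D, both C–C bonds that hold the CH=CH unit (aryl C3′–CH= and =CH–C(CH3)2). The C2′–prenyl bond.
2. Enabling feature: O4′ of ring B carries a tertiary O–C(CH3)2 carbon, and only one of its ortho carbons, C3′, is free, because C5′ bears oxygen. Written as an aryloxyisobutyric acid, this carbon gives a stabilised radical on decarboxylation. That radical takes up a two-carbon acceptor and closes on C3′. Ring D therefore comes from phenol, acetone, CHCl3 and a vinyl sulfoxide used as an acetylene equivalent; the helpers CO2 and PhSOH leave again.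
3. Forward order: ring B is dressed first (acid side chain, Br, prenyl) and ring D is closed by the radical annulation. The ring A aldehyde is joined by Claisen–Schmidt condensation and ring C is closed by Mitsunobu etherification. Claisen rearrangement and demethylation finish the route.
4. Stereochemistry: the only stereocentre, C2, is set by catalyst-controlled asymmetric transfer hydrogenation to the (R)-carbinol. Ring closure with inversion then gives (2S).

Key step: step 5

Remark: 10 arises as a mixture of diastereomers at C4 and sulfur and is drawn without descriptors; both centres disappear within the same step.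

**Step 1**
Reactants: 1 acetovanillone [1-(4-hydroxy-3-methoxyphenyl)ethan-1-one]; 2 acetone
Product: 4 2-(4-acetyl-2-methoxyphenoxy)-2-methylpropanoic acid, via dichlorodimethyloxirane 3 (not isolated)
Conditions: NaOH (powder), CHCl3 (slow addition), acetone, 0 °C to reflux; acidic work-up
Reagents that add atoms: chloroform ClC(Cl)Cl; sodium hydroxide [Na+].[OH-]
Why: Bargellini reaction, in which trichloromethide adds to acetone, the derived gem-dichloroepoxide 3 is opened at its tertiary carbon by the only phenoxide of 1 and the acyl chloride is hydrolysed, a standard entry to hindered 2-aryloxyisobutyric acids.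

**Step 2**
Reactants: 4 2-(4-acetyl-2-methoxyphenoxy)-2-methylpropanoic acid
Product: 5 2-(4-acetyl-5-bromo-2-methoxyphenoxy)-2-methylpropanoic acid
Conditions: NBS, MeCN, 0 °C to rt, dark
Reagents that add atoms: N-bromosuccinimide O=C1CCC(=O)N1Br
Why: Electrophilic aromatic bromination, in which the methoxy group is the strongest donor (the aryloxy oxygen is conjugated with the para acetyl group), so bromine should enter para to it and ortho to the acetyl group as in 3,4-dialkoxyacetophenones, while the polar acid-free medium disfavours α-bromination of the ketone.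

**Step 3**
Reactants: 5 2-(4-acetyl-5-bromo-2-methoxyphenoxy)-2-methylpropanoic acid; 6 prenylboronic acid pinacol ester
Product: 7 2-[4-acetyl-2-methoxy-5-(3-methylbut-2-en-1-yl)phenoxy]-2-methylpropanoic acid
Conditions: Pd(dppf)Cl2 (5 mol %), K3PO4, THF/H2O, 65 °C; acidic work-up
Reagents that add atoms: none
Why: Suzuki–Miyaura coupling of an aryl bromide with a prenylboronate, which with a bisphosphine-ligated palladium catalyst should couple mainly at the unsubstituted allyl terminus to give the linear prenyl arene, the acid travelling as its carboxylate.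

**Step 4**
Reactants: 7 2-[4-acetyl-2-methoxy-5-(3-methylbut-2-en-1-yl)phenoxy]-2-methylpropanoic acid
Product: 8 1,3-dioxoisoindolin-2-yl 2-[4-acetyl-2-methoxy-5-(3-methylbut-2-en-1-yl)phenoxy]-2-methylpropanoate
Conditions: N-hydroxyphthalimide, N,N'-diisopropylcarbodiimide (DIC), DMAP (10 mol %), CH2Cl2, rt
Reagents that add atoms: N-hydroxyphthalimide O=C1c2ccccc2C(=O)N1O
Why: Steglich-type carbodiimide esterification, routine even for α,α-disubstituted acids, turns the carboxyl group into a redox-active ester.

**Step 5**
Reactants: 8 redox-active ester; 9 phenyl vinyl sulfoxide (racemic)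
Product: 11 1-[8-methoxy-2,2-dimethyl-5-(3-methylbut-2-en-1-yl)-2H-chromen-6-yl]ethan-1-one, via 4-(phenylsulfinyl)chroman 10 (not isolated)
Conditions: fac-Ir(ppy)3 (1 mol %), 9 (3 equiv), MeCN, 450 nm LEDs, rt, argon; then solvent change to toluene, 100 °C
Reagents that add atoms: none
Why: Proposed new method: the excited photocatalyst gives one electron to the N-acyloxyphthalimide of 8, which loses phthalimide anion and CO2 and leaves the tertiary, oxygen-stabilised, nucleophilic radical ArO–C(CH3)2•; this adds to the CH2 terminus of the electron-poor alkene 9 (first bond), the electrophilic α-sulfinyl radical attacks the ring carbon ortho to the ether oxygen (second bond), the oxidised photocatalyst (tetravalent iridium) takes an electron from the cyclohexadienyl radical and phthalimide anion takes the proton, so the annulation to 10 is redox-neutral, and warming then expels PhSOH by syn elimination to give 11. The closest known reaction type is the photoredox decarboxylative radical (4+2) annulation of aryloxyalkyl N-hydroxyphthalimide esters with acrylates and related electron-poor alkenes to chromans, joined here to the classical use of phenyl vinyl sulfoxide as an acetylene equivalent; a vinyl sulfoxide has not been shown as the acceptor and the annulation has not been coupled with a sulfoxide elimination. The pyran ring closes by six-membered homolytic aromatic substitution (formally 6-endo-trig on the ipso–ortho bond), favoured by the gem-dimethyl group, while the competing 5-exo ipso attack is reversible because its only exit would expel an alkoxyl radical. The carbon and sulfur stereocentres of 10 are not controlled and need not be, since both are erased by the elimination, which can run only toward C3 because the other β-carbon is aromatic. Site selectivity comes from the substrate, as one ortho carbon bears the methoxy group and only the one next to the prenyl group is free; chemoselectivity comes from polarity, as the nucleophilic radical ignores the electron-rich prenyl alkene and an activated acceptor in excess outruns its oxidation to the oxocarbenium ion, which unactivated acetylene would not. An sp3 carbon at C4 lets the sulfinyl group stand pseudoaxial, away from the neighbouring prenyl group, and the neutral thermal removal of the helper spares the methyl ketone and the prenyl group, which base-induced loss of a sulfinate from the analogous sulfone might not.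

**Step 6**
Reactants: 12 2,4-dihydroxybenzaldehyde; 13 prenyl bromide (1-bromo-3-methylbut-2-ene)
Product: 14 2-hydroxy-4-[(3-methylbut-2-en-1-yl)oxy]benzaldehyde
Conditions: K2CO3 (1.1 equiv), acetone, reflux
Reagents that add atoms: none
Why: Williamson ether synthesis, selective for the 4-OH because the 2-OH is held in a hydrogen bond to the aldehyde and is the less acidic and less nucleophilic site.

**Step 7**
Reactants: 11 chromenyl methyl ketone; 14 2-hydroxy-4-(prenyloxy)benzaldehyde
Product: 15 (E)-3-{2-hydroxy-4-[(3-methylbut-2-en-1-yl)oxy]phenyl}-1-[8-methoxy-2,2-dimethyl-5-(3-methylbut-2-en-1-yl)-2H-chromen-6-yl]prop-2-en-1-one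
Conditions: KOH, EtOH, rt; work-up at pH 6
Reagents that add atoms: none
Why: Claisen–Schmidt condensation of a methyl ketone with a non-enolisable aldehyde followed by E1cB dehydration to the (E)-enone, the 2-OH being carried as phenoxide while the prenyl ether keeps the para oxygen from becoming a second, deactivating phenoxide.

**Step 8**
Reactants: 15 (E)-2-hydroxychalcone
Product: 17 2-{(3R)-3-hydroxy-3-[8-methoxy-2,2-dimethyl-5-(3-methylbut-2-en-1-yl)-2H-chromen-6-yl]propyl}-5-[(3-methylbut-2-en-1-yl)oxy]phenol, via saturated ketone 16 (not isolated)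
Conditions: RuCl[(R,R)-TsDPEN](p-cymene) (3 mol %), HCO2H/Et3N 5:2, EtOAc, 40 °C, dark
Reagents that add atoms: none
Why: Noyori–Ikariya asymmetric transfer hydrogenation run as a domino process, in which the ruthenium hydride first reduces the enone C=C by 1,4-addition and then the aryl ketone 16, the (R,R)-catalyst delivering hydride to the face that gives the (R)-carbinol as with acetophenone-type ketones, while isolated and styrene-type alkenes are not touched.

**Step 9**
Reactants: 17 (R)-carbinol phenol
Product: 18 (2S)-2-[8-methoxy-2,2-dimethyl-5-(3-methylbut-2-en-1-yl)-2H-chromen-6-yl]-7-[(3-methylbut-2-en-1-yl)oxy]chroman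
Conditions: PPh3, DIAD, THF, 0 °C to rt
Reagents that add atoms: none
Why: Intramolecular Mitsunobu etherification, in which the only free phenol displaces the activated benzylic oxygen (6-exo-tet) with inversion and so turns the (R)-carbinol into the (2S)-flavan.

**Step 10**
Reactants: 18 (2S)-7-O-prenylflavan
Product: 19 (2S)-2-[8-methoxy-2,2-dimethyl-5-(3-methylbut-2-en-1-yl)-2H-chromen-6-yl]-6-(2-methylbut-3-en-2-yl)chroman-7-ol (5′-O-methylkazinol H)
Conditions: N,N-diethylaniline, 190 °C, argon
Reagents that add atoms: none
Why: Aromatic Claisen rearrangement of the aryl prenyl ether with allyl inversion places the 1,1-dimethylallyl group ortho to the freed 7-OH, C6 being preferred over C8 because it is para to the donor O1 and unhindered whereas C8 lies between two oxygens, the basic solvent suppressing acid-catalysed cyclisation of the product and C2 taking no part.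

**Step 11**
Reactants: 19 5′-O-methylkazinol H
Product: 20 kazinol H
Conditions: NaSEt (excess), DMF, 120 °C; work-up at pH 6–7
Reagents that add atoms: none
Why: SN2 demethylation of the aryl methyl ether by thiolate, chosen because the basic, non-acidic medium should leave the chromene, both prenyl-type groups and the benzylic ether stereocentre intact, neither phenoxide being conjugated with C2.

**Compound list**
1 | acetovanillone, 1-(4-hydroxy-3-methoxyphenyl)ethan-1-one | CC(=O)c1ccc(O)c(OC)c1 | starting material
2 | acetone | CC(C)=O | starting material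
3 | 2,2-dichloro-3,3-dimethyloxirane (not isolated) | CC1(C)OC1(Cl)Cl | intermediate
4 | 2-(4-acetyl-2-methoxyphenoxy)-2-methylpropanoic acid | CC(=O)c1ccc(OC(C)(C)C(=O)O)c(OC)c1 | intermediate
5 | 2-(4-acetyl-5-bromo-2-methoxyphenoxy)-2-methylpropanoic acid | CC(=O)c1cc(OC)c(OC(C)(C)C(=O)O)cc1Br | intermediate
6 | prenylboronic acid pinacol ester | CC(C)=CCB1OC(C)(C)C(C)(C)O1 | starting material
7 | 2-[4-acetyl-2-methoxy-5-(3-methylbut-2-en-1-yl)phenoxy]-2-methylpropanoic acid | CC(=O)c1cc(OC)c(OC(C)(C)C(=O)O)cc1CC=C(C)C | intermediate
8 | 1,3-dioxoisoindolin-2-yl ester of 7 | CC(=O)c1cc(OC)c(OC(C)(C)C(=O)ON2C(=O)c3ccccc3C2=O)cc1CC=C(C)C | intermediate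
9 | phenyl vinyl sulfoxide (racemic) | C=CS(=O)c1ccccc1 | starting material
10 | 1-[8-methoxy-2,2-dimethyl-5-(3-methylbut-2-en-1-yl)-4-(phenylsulfinyl)chroman-6-yl]ethan-1-one (diastereomer mixture, not isolated) | CC(=O)c1cc(OC)c2OC(C)(C)CC(S(=O)c3ccccc3)c2c1CC=C(C)C | intermediate
11 | 1-[8-methoxy-2,2-dimethyl-5-(3-methylbut-2-en-1-yl)-2H-chromen-6-yl]ethan-1-one | CC(=O)c1cc(OC)c2OC(C)(C)C=Cc2c1CC=C(C)C | intermediate
12 | 2,4-dihydroxybenzaldehyde | O=Cc1ccc(O)cc1O | starting material
13 | prenyl bromide | CC(C)=CCBr | starting material
14 | 2-hydroxy-4-[(3-methylbut-2-en-1-yl)oxy]benzaldehyde | O=Cc1ccc(OCC=C(C)C)cc1O | intermediate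
15 | (E)-2-hydroxychalcone | O=C(/C=C/c1ccc(OCC=C(C)C)cc1O)c1cc(OC)c2OC(C)(C)C=Cc2c1CC=C(C)C | intermediate
16 | saturated ketone (dihydrochalcone, not isolated) | O=C(CCc1ccc(OCC=C(C)C)cc1O)c1cc(OC)c2OC(C)(C)C=Cc2c1CC=C(C)C | intermediate
17 | (R)-1,3-diarylpropan-1-ol | O[C@H](CCc1ccc(OCC=C(C)C)cc1O)c1cc(OC)c2OC(C)(C)C=Cc2c1CC=C(C)C | intermediate
18 | (2S)-7-O-prenylflavan | CC(C)=CCOc1ccc2c(c1)O[C@H](c1cc(OC)c3c(c1CC=C(C)C)C=CC(C)(C)O3)CC2 | intermediate
19 | 5′-O-methylkazinol H | C=CC(C)(C)c1cc2c(cc1O)O[C@H](c1cc(OC)c3c(c1CC=C(C)C)C=CC(C)(C)O3)CC2 | intermediate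
20 | kazinol H | C=CC(C)(C)c1cc2c(cc1O)O[C@H](c1cc(O)c3c(c1CC=C(C)C)C=CC(C)(C)O3)CC2 | target

**Total step count:** 11. **Longest linear sequence:** 10 (steps 1–5 and 7–11).

**Steps most likely to fail**

Step 5 (labelled step). Three processes may go wrong:
- oxidation of the tertiary radical to the oxocarbenium ion before it adds to the acceptor;
- slow closure onto the hindered ortho carbon, with premature hydrogen abstraction;
- capture of the sulfenic acid by the alkenes during the thermolysis.

The fallback uses known chemistry and is sigmatropic instead of radical. It sets out from 1 and comes back at 11. Copper-catalysed O-alkylation of 1 with 3-chloro-3-methylbut-1-yne (CuCl2, DBU, MeCN, 0 °C) should give the aryl 1,1-dimethylpropargyl ether F1. NBS in MeCN should brominate para to the methoxy group to give the bromo propargyl ether F2. Suzuki–Miyaura coupling with 6 should give the prenylated propargyl ether F3. Heating in xylene at 140 °C should then trigger propargyl Claisen rearrangement to the only free ortho carbon, 1,5-hydrogen shift and oxa-6π electrocyclisation to 11.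

Step 10. Three processes may go wrong:
- poor regioselectivity of the [3,3] shift, with migration to C8;
- thermal ring-opening chemistry of ring D;
- follow-up cyclisation of the freed phenol onto the vinyl group.

The fallback replaces the rearrangement by a regiodefined cross-coupling. It sets out from 11 and comes back at 20. Claisen–Schmidt condensation of 11 with commercial 5-bromo-2-hydroxy-4-methoxybenzaldehyde should give the bromochalcone F4. The domino transfer hydrogenation of step 8 should give the (R)-bromocarbinol F5. Mitsunobu closure should give the (2S)-6-bromo-7-methoxyflavan F6. A ligand-controlled, branched-selective Suzuki–Miyaura coupling with 6 (Pd(OAc)2, bulky biarylphosphine, K3PO4, aqueous THF) should give 7,5′-di-O-methylkazinol H F7. NaSEt in DMF should cleave both methyl ethers to 20.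

Step 9. The activated, electron-rich benzylic alcohol may ionise before displacement, with loss of enantiomeric purity, or it may eliminate to the styrene. The fallback makes the ring C ether bond at the aromatic carbon, so the stereocentre is not touched. It sets out from 11 and comes back at 18. Commercial 2-bromo-4-hydroxybenzaldehyde and 13 (K2CO3, acetone) should give 2-bromo-4-(prenyloxy)benzaldehyde F8. Claisen–Schmidt condensation with 11 should give the 2-bromochalcone F9. Domino transfer hydrogenation with RuCl[(S,S)-TsDPEN](p-cymene) should give the (S)-bromocarbinol F10. An intramolecular Ullmann-type O-arylation (CuI, 1,10-phenanthroline, Cs2CO3, toluene, 110 °C) should close ring C with retention to 18.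

**Further compounds**
F1 | step 5 | 1-{3-methoxy-4-[(2-methylbut-3-yn-2-yl)oxy]phenyl}ethan-1-one | CC(=O)c1ccc(OC(C)(C)C#C)c(OC)c1
F2 | step 5 | 1-{2-bromo-5-methoxy-4-[(2-methylbut-3-yn-2-yl)oxy]phenyl}ethan-1-one | CC(=O)c1cc(OC)c(OC(C)(C)C#C)cc1Br
F3 | step 5 | 1-{5-methoxy-4-[(2-methylbut-3-yn-2-yl)oxy]-2-(3-methylbut-2-en-1-yl)phenyl}ethan-1-one | CC(=O)c1cc(OC)c(OC(C)(C)C#C)cc1CC=C(C)C
F4 | step 10 | (E)-3-(5-bromo-2-hydroxy-4-methoxyphenyl)-1-[8-methoxy-2,2-dimethyl-5-(3-methylbut-2-en-1-yl)-2H-chromen-6-yl]prop-2-en-1-one | O=C(/C=C/c1cc(Br)c(OC)cc1O)c1cc(OC)c2OC(C)(C)C=Cc2c1CC=C(C)C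
F5 | step 10 | 4-bromo-2-{(3R)-3-hydroxy-3-[8-methoxy-2,2-dimethyl-5-(3-methylbut-2-en-1-yl)-2H-chromen-6-yl]propyl}-5-methoxyphenol | O[C@H](CCc1cc(Br)c(OC)cc1O)c1cc(OC)c2OC(C)(C)C=Cc2c1CC=C(C)C
F6 | step 10 | (2S)-6-bromo-7-methoxy-2-[8-methoxy-2,2-dimethyl-5-(3-methylbut-2-en-1-yl)-2H-chromen-6-yl]chroman | Brc1cc2c(cc1OC)O[C@H](c1cc(OC)c3c(c1CC=C(C)C)C=CC(C)(C)O3)CC2
F7 | step 10 | 7,5′-di-O-methylkazinol H | C=CC(C)(C)c1cc2c(cc1OC)O[C@H](c1cc(OC)c3c(c1CC=C(C)C)C=CC(C)(C)O3)CC2
F8 | step 9 | 2-bromo-4-[(3-methylbut-2-en-1-yl)oxy]benzaldehyde | O=Cc1ccc(OCC=C(C)C)cc1Br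
F9 | step 9 | (E)-3-{2-bromo-4-[(3-methylbut-2-en-1-yl)oxy]phenyl}-1-[8-methoxy-2,2-dimethyl-5-(3-methylbut-2-en-1-yl)-2H-chromen-6-yl]prop-2-en-1-one | O=C(/C=C/c1ccc(OCC=C(C)C)cc1Br)c1cc(OC)c2OC(C)(C)C=Cc2c1CC=C(C)C
F10 | step 9 | (1S)-3-{2-bromo-4-[(3-methylbut-2-en-1-yl)oxy]phenyl}-1-[8-methoxy-2,2-dimethyl-5-(3-methylbut-2-en-1-yl)-2H-chromen-6-yl]propan-1-ol | O[C@@H](CCc1ccc(OCC=C(C)C)cc1Br)c1cc(OC)c2OC(C)(C)C=Cc2c1CC=C(C)C
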